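The decalin is cut across both rings at once: C1–C2 and C5–C10 (eudesmane numbering) come from one intramolecular Diels–Alder reaction. It exploits the C5–C10 edge shared by rings A and B and the C3=C4 alkene that ring A can carry as the precursor of the 3,4-diol. The precursor is an (E,E)-trienoyl oxazolidinone: C2=C3–C4=C5 diene, C1=C10 enoyl dienophile bearing the C14 methyl, four-carbon tether C6–C9 with C8 masked as a dioxolane, and a removable carboxyl on C1. The cycloaddition closes both rings and sets C10, C5 and C1. Decarboxylation, C7 isopropylidenation, osmylation, angeloylation and a singlet-oxygen ene reaction complete the target.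

Key step: step 10

Remark: eudesmane numbering is used for the bicyclic compounds; on the chelated s-cis model the diene adds to the dienophile face remote from the benzyl group, so the (R)-4-benzyl auxiliary is used because it is the antipode that leads to the 5R,10R series of the target (the S auxiliary would give the enantiomeric decalin), and aldol adduct 28 is carried as a C7 epimer mixture since C7 becomes sp2 in step 15.

Step 1
Reactants: 1 (E)-3-methylpent-2-en-4-yn-1-ol
Product: 2 (E)-3-methylpenta-2,4-dien-1-ol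
Conditions: H2 (1 atm), Pd/CaCO3 poisoned with Pb(OAc)2 (Lindlar catalyst), quinoline, hexane, rt
Reagents that add atoms: none
Why: Semihydrogenation over poisoned palladium should stop at the alkene because the terminal alkyne binds far more strongly than the resulting diene, and the E geometry of the trisubstituted alkene is not touched (Lindlar reduction).

Step 2
Reactants: 2 (E)-3-methylpenta-2,4-dien-1-ol
Product: 3 (E)-5-bromo-3-methylpenta-1,3-diene
Conditions: PBr3 (0.4 equiv), pyridine (cat.), Et2O, −20 to 0 °C; used crude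
Reagents that add atoms: phosphorus tribromide, BrP(Br)Br
Why: Bromide displaces the phosphite ester of the primary allylic alcohol in an SN2 reaction at low temperature, which should keep the E-diene intact, and the labile bromide is used at once.

Step 3
Reactants: 4 N-methoxy-N-methyl-3-oxobutanamide; 3 (E)-5-bromo-3-methylpenta-1,3-diene
Product: 6 (6E)-N-methoxy-N,7-dimethyl-3-oxonona-6,8-dienamide, via sodium lithium dianion of the keto amide 5 (not isolated)
Conditions: NaH, THF, 0 °C; n-BuLi, 0 °C; then 3, 0 °C to rt; aqueous work-up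
Reagents that add atoms: none
Why: In the dianion of a 1,3-dicarbonyl compound the terminal γ-carbanion is the more nucleophilic site and displaces the primary allylic bromide (dianion γ-alkylation), which forms the C6–C7 bond.

Step 4
Reactants: 6 (6E)-N-methoxy-N,7-dimethyl-3-oxonona-6,8-dienamide
Product: 7 N-methoxy-N-methyl-2-{2-[(3E)-4-methylhexa-3,5-dien-1-yl]-1,3-dioxolan-2-yl}acetamide
Conditions: TMSOCH2CH2OTMS, TMSOTf (cat.), CH2Cl2, −78 to −20 °C; pyridine quench
Reagents that add atoms: 1,2-bis(trimethylsilyloxy)ethane, C[Si](C)(C)OCCO[Si](C)(C)C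
Why: Silyl-transfer ketalisation under aprotic conditions at low temperature should convert the C8 ketone into the dioxolane without harming the acid-sensitive diene, and masking C8 at this stage prevents the later C1=C10 alkene from migrating into conjugation with a ketone.

Step 5
Reactants: 7 N-methoxy-N-methyl-2-{2-[(3E)-4-methylhexa-3,5-dien-1-yl]-1,3-dioxolan-2-yl}acetamide; 8 ethyl acetate
Product: 10 ethyl 4-{2-[(3E)-4-methylhexa-3,5-dien-1-yl]-1,3-dioxolan-2-yl}-3-oxobutanoate, via lithium enolate of ethyl acetate 9 (not isolated)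
Conditions: LiN(i-Pr)2 (from n-BuLi and i-Pr2NH), 8, THF, −78 °C; then 7, −78 to 0 °C; aqueous work-up
Reagents that add atoms: none
Why: The ester enolate adds once to the Weinreb amide and the chelated tetrahedral adduct persists until work-up, so the β-keto ester should form without over-addition (Claisen-type acylation of an ester enolate).

Step 6
Reactants: 10 ethyl 4-{2-[(3E)-4-methylhexa-3,5-dien-1-yl]-1,3-dioxolan-2-yl}-3-oxobutanoate
Product: 12 ethyl (2Z)-3-[(diethoxyphosphoryl)oxy]-4-{2-[(3E)-4-methylhexa-3,5-dien-1-yl]-1,3-dioxolan-2-yl}but-2-enoate, via sodium Z-enolate of the keto ester 11 (not isolated)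
Conditions: NaH, Et2O, 0 °C; ClP(O)(OEt)2, 0 °C to rt
Reagents that add atoms: diethyl chlorophosphate, CCOP(=O)(Cl)OCC
Why: In ether the sodium ion holds the enolate oxygen cis to the ester carbonyl, so O-phosphorylation of this chelate should give the Z-enol phosphate.

Step 7
Reactants: 12 ethyl (2Z)-3-[(diethoxyphosphoryl)oxy]-4-{2-[(3E)-4-methylhexa-3,5-dien-1-yl]-1,3-dioxolan-2-yl}but-2-enoate
Product: 13 ethyl (2E,8E)-5,5-(ethylenedioxy)-3,9-dimethylundeca-2,8,10-trienoate
Conditions: Me2CuLi (from MeLi and CuI, copper monoiodide), Et2O, −78 to −45 °C; aqueous work-up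
Reagents that add atoms: lithium dimethylcuprate, [Li+].C[Cu-]C
Why: The cuprate replaces the enol phosphate by methyl with retention of alkene geometry (addition–elimination at the β-carbon of the enoate), so the C14 methyl should end cis to the ester and the C9 chain trans, which is the 2E dienophile geometry.

Step 8
Reactants: 13 ethyl (2E,8E)-5,5-(ethylenedioxy)-3,9-dimethylundeca-2,8,10-trienoate
Product: 14 (2E,8E)-5,5-(ethylenedioxy)-3,9-dimethylundeca-2,8,10-trienoic acid
Conditions: LiOH, THF/MeOH/H2O, rt; then 1 M HCl to pH 4 at 0 °C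
Reagents that add atoms: lithium hydroxide, [Li+].[OH-]
Why: Saponification followed by brief cold acidification should give the acid, since the dioxolane and both alkene geometries are stable to aqueous base.

Step 9
Reactants: 14 (2E,8E)-5,5-(ethylenedioxy)-3,9-dimethylundeca-2,8,10-trienoic acid; 15 (R)-4-benzyloxazolidin-2-one
Product: 18 (R)-4-benzyl-3-[(2E,8E)-5,5-(ethylenedioxy)-3,9-dimethylundeca-2,8,10-trienoyl]oxazolidin-2-one, via pivalic mixed anhydride 16 (not isolated), via lithiated oxazolidinone 17 (not isolated)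
Conditions: PivCl, Et3N, THF, −78 to 0 °C; then 15/n-BuLi (THF, −78 °C), −78 to 0 °C
Reagents that add atoms: none
Why: The lithiated oxazolidinone attacks the less hindered enoyl carbonyl of the mixed anhydride (N-acylation), and acylating at −78 °C without excess amine should avoid deconjugation through a vinylketene.

Step 10
Reactants: 18 (R)-4-benzyl-3-[(2E,8E)-5,5-(ethylenedioxy)-3,9-dimethylundeca-2,8,10-trienoyl]oxazolidin-2-one
Product: 20 (R)-4-benzyl-3-{[(4a'S,8'R,8a'R)-5',8a'-dimethyl-3',4',4a',7',8',8a'-hexahydro-1'H-spiro[1,3-dioxolane-2,2'-naphthalen]-8'-yl]carbonyl}oxazolidin-2-one, via dimethylaluminium imide chelate 19 (not isolated)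
Conditions: Me2AlCl (1.5–2 equiv), CH2Cl2, −30 to 0 °C; then aq. potassium sodium tartrate (KNaC4H4O6)
Reagents that add atoms: none
Why: Me2AlCl turns the imide into the cationic bidentate chelate 19 with the enoyl group s-cis, and the tethered diene adds across C1=C10 in a concerted but asynchronous [4+2] cycloaddition in which bonding at the β-carbon C10 runs ahead, the closest known reaction type being the dialkylaluminium-chloride-promoted intramolecular Diels–Alder reaction of (E,E)-trienoyl oxazolidinones. Ring B (C5 to C10) is closed through the four-carbon tether C6–C9 in a chair-like array, formally a 6-exo attack of the diene terminus C5 on C10, and ring A (C1 to C5 plus C10) is the new cyclohexene of the cycloaddition, closed when C2 bonds to C1. C10 is set by the auxiliary: the benzyl group of the (R)-oxazolidinone covers one face of the planar chelate, the diene adds to the open C1-re/C10-si face and the C10 methyl ends β (10R). C5 is set relative to C10 by the endo mode, with the chelated acyl group under the diene and the tether anti to it, so that H-5 is trans to the C10 methyl (trans-fused), and C1 follows from the E geometry of the dienophile by suprafacial addition, the acyl group cis to that methyl. The step needs the endo over the exo mode and one dienophile face; the first is secured by the terminally activated E-dienophile held in the chelate, the second by the benzyl group, and both depend on the geometric purity of C1=C10 fixed in steps 6 and 7. The C4 methyl stays on the sp2 diene carbon, so C3=C4 is left for step 16.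

Step 11
Reactants: 20 (R)-4-benzyl-3-{[(4a'S,8'R,8a'R)-5',8a'-dimethyl-3',4',4a',7',8',8a'-hexahydro-1'H-spiro[1,3-dioxolane-2,2'-naphthalen]-8'-yl]carbonyl}oxazolidin-2-one
Product: 22 (4a'S,8'R,8a'R)-5',8a'-dimethyl-3',4',4a',7',8',8a'-hexahydro-1'H-spiro[1,3-dioxolane-2,2'-naphthalene]-8'-carboxylic acid, via lithium peroxycarboxylate 21 (not isolated)
Conditions: LiOH, H2O2 (30%), THF/H2O, 0 °C; Na2SO3; 1 M HCl to pH 3–4 at 0 °C
Reagents that add atoms: hydrogen peroxide, OO
Why: Hydroperoxide anion attacks the exocyclic imide carbonyl selectively even when it is hindered, and sulfite reduces the resulting percarboxylate to the acid while the auxiliary is released intact (peroxide-assisted imide cleavage).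

Step 12
Reactants: 22 (4a'S,8'R,8a'R)-5',8a'-dimethyl-3',4',4a',7',8',8a'-hexahydro-1'H-spiro[1,3-dioxolane-2,2'-naphthalene]-8'-carboxylic acid
Product: 24 (4a'R,8a'R)-5',8a'-dimethyl-3',4',4a',7',8',8a'-hexahydro-1'H-spiro[1,3-dioxolane-2,2'-naphthalene], via thiohydroxamate ester 23 (not isolated)
Conditions: N-hydroxypyridine-2-thione, DCC, DMAP (cat.), CH2Cl2, rt, dark; then t-BuSH, PhH, hν (tungsten lamp), rt
Reagents that add atoms: none
Why: The thiohydroxamate ester fragments under visible light to the C1 radical with loss of CO2, and hydrogen transfer from the thiol should give the C1 methylene (Barton decarboxylation), which removes the C1 stereocentre without touching C5 or C10.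

Step 13
Reactants: 24 (4a'R,8a'R)-5',8a'-dimethyl-3',4',4a',7',8',8a'-hexahydro-1'H-spiro[1,3-dioxolane-2,2'-naphthalene]
Product: 25 (4aR,8aR)-5,8a-dimethyl-3,4,4a,7,8,8a-hexahydronaphthalen-2(1H)-one
Conditions: 1 M HCl, THF, rt
Reagents that add atoms: water, O
Why: Acid-catalysed hydrolysis of the dioxolane should free the C8 ketone under conditions too mild to move the C3=C4 alkene.

Step 14
Reactants: 25 (4aR,8aR)-5,8a-dimethyl-3,4,4a,7,8,8a-hexahydronaphthalen-2(1H)-one; 26 acetone
Product: 28 (4aR,8aR)-3-(2-hydroxypropan-2-yl)-5,8a-dimethyl-3,4,4a,7,8,8a-hexahydronaphthalen-2(1H)-one, via lithium C7 enolate 27 (not isolated)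
Conditions: LiN(i-Pr)2 (from n-BuLi and i-Pr2NH), THF, −78 °C; 26, −78 °C; AcOH quench at −78 °C
Reagents that add atoms: none
Why: Kinetic deprotonation of the C8 ketone should occur at C7 because C9 is flanked by the quaternary C10, and the enolate adds to acetone at low temperature (directed aldol addition), the C7 configuration being irrelevant.

Step 15
Reactants: 28 (4aR,8aR)-3-(2-hydroxypropan-2-yl)-5,8a-dimethyl-3,4,4a,7,8,8a-hexahydronaphthalen-2(1H)-one
Product: 30 (4aR,8aR)-5,8a-dimethyl-3-(propan-2-ylidene)-3,4,4a,7,8,8a-hexahydronaphthalen-2(1H)-one, via tertiary mesylate 29 (not isolated)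
Conditions: MsCl, Et3N, CH2Cl2, 0 °C to rt; then DBU, rt
Reagents that add atoms: none
Why: The tertiary alcohol is mesylated through sulfene and the β-mesyloxy ketone eliminates through its enolate (E1cB), while DBU moves any isopropenyl isomer into conjugation, so the tetrasubstituted C7=C11 enone should result.

Step 16
Reactants: 30 (4aR,8aR)-5,8a-dimethyl-3-(propan-2-ylidene)-3,4,4a,7,8,8a-hexahydronaphthalen-2(1H)-one
Product: 31 (4aR,5S,6R,8aR)-5,6-dihydroxy-5,8a-dimethyl-3-(propan-2-ylidene)octahydronaphthalen-2(1H)-one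
Conditions: OsO4 (2 mol %), NMO, t-BuOH/H2O, rt
Reagents that add atoms: osmium tetroxide, O=[Os](=O)(=O)=O; N-methylmorpholine N-oxide, C[N+]1([O-])CCOCC1; water, O
Why: OsO4 adds suprafacially to the electron-rich trisubstituted C3=C4 alkene much faster than to the electron-poor tetrasubstituted C7=C11 enone, and it should approach the α face because the axial C10 methyl shields the β face, which sets C3 (R) and C4 (S) as the 3α,4α-cis-diol (catalytic syn-dihydroxylation).

Step 17
Reactants: 31 (4aR,5S,6R,8aR)-5,6-dihydroxy-5,8a-dimethyl-3-(propan-2-ylidene)octahydronaphthalen-2(1H)-one; 32 angelic acid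
Product: 34 (3R,4S,5R,10R)-4-hydroxy-8-oxoeudesm-7(11)-en-3-yl (Z)-2-methylbut-2-enoate, via angelic trichlorobenzoic mixed anhydride 33 (not isolated)
Conditions: 32, 2,4,6-trichlorobenzoyl chloride, Et3N, toluene, rt; then 31, toluene, 75 °C
Reagents that add atoms: none
Why: The secondary C3 hydroxyl attacks the less hindered angeloyl carbonyl of the mixed anhydride while the tertiary C4 hydroxyl stays inert, and the absence of a nucleophilic catalyst should preserve the Z geometry (Yamaguchi-type esterification).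

Step 18
Reactants: 34 (3R,4S,5R,10R)-4-hydroxy-8-oxoeudesm-7(11)-en-3-yl (Z)-2-methylbut-2-enoate
Product: 35 (3R,4S,5R,10R)-11-hydroperoxy-4-hydroxy-8-oxoeudesm-6-en-3-yl (Z)-2-methylbut-2-enoate
Conditions: O2, hν (visible), tetraphenylporphyrin (cat.), CH2Cl2, 0 °C
Reagents that add atoms: oxygen, O=O
Why: Singlet oxygen should react with the tetrasubstituted enone alkene in a Schenck ene reaction that, as is usual for α,β-unsaturated carbonyl compounds, takes the allylic hydrogen from the group geminal to the carbonyl (C6) and delivers oxygen to the β-carbon C11, so the alkene moves to C6=C7 and the tertiary hydroperoxide forms without a new stereocentre, the ester-conjugated trisubstituted angelate alkene being much less reactive.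

Compound list

1 | (E)-3-methylpent-2-en-4-yn-1-ol | OC/C=C(\C)C#C | starting material
2 | (E)-3-methylpenta-2,4-dien-1-ol | OC/C=C(\C)C=C | intermediate
3 | (E)-5-bromo-3-methylpenta-1,3-diene | BrC/C=C(\C)C=C | intermediate
4 | N-methoxy-N-methyl-3-oxobutanamide | CC(=O)CC(=O)N(C)OC | starting material
5 | sodium lithium dianion of 4 | [Na+].[Li+].[CH2-]C(=O)[CH-]C(=O)N(C)OC | intermediate
6 | (6E)-N-methoxy-N,7-dimethyl-3-oxonona-6,8-dienamide | CON(C)C(=O)CC(=O)CC/C=C(\C)C=C | intermediate
7 | N-methoxy-N-methyl-2-{2-[(3E)-4-methylhexa-3,5-dien-1-yl]-1,3-dioxolan-2-yl}acetamide | CON(C)C(=O)CC1(CC/C=C(\C)C=C)OCCO1 | intermediate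
8 | ethyl acetate | CCOC(C)=O | starting material
9 | lithium enolate of ethyl acetate | [Li+].C=C([O-])OCC | intermediate
10 | ethyl 4-{2-[(3E)-4-methylhexa-3,5-dien-1-yl]-1,3-dioxolan-2-yl}-3-oxobutanoate | CCOC(=O)CC(=O)CC1(CC/C=C(\C)C=C)OCCO1 | intermediate
11 | sodium (Z)-enolate of 10 (enolate oxygen cis to the ester) | [Na+].CCOC(=O)/C=C(\[O-])CC1(CC/C=C(\C)C=C)OCCO1 | intermediate
12 | ethyl (2Z)-3-[(diethoxyphosphoryl)oxy]-4-{2-[(3E)-4-methylhexa-3,5-dien-1-yl]-1,3-dioxolan-2-yl}but-2-enoate | CCOC(=O)/C=C(\OP(=O)(OCC)OCC)CC1(CC/C=C(\C)C=C)OCCO1 | intermediate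
13 | ethyl (2E,8E)-5,5-(ethylenedioxy)-3,9-dimethylundeca-2,8,10-trienoate | CCOC(=O)/C=C(\C)CC1(CC/C=C(\C)C=C)OCCO1 | intermediate
14 | (2E,8E)-5,5-(ethylenedioxy)-3,9-dimethylundeca-2,8,10-trienoic acid | OC(=O)/C=C(\C)CC1(CC/C=C(\C)C=C)OCCO1 | intermediate
15 | (R)-4-benzyloxazolidin-2-one | O=C1OC[C@@H](Cc2ccccc2)N1 | starting material
16 | pivalic mixed anhydride of 14 | CC(C)(C)C(=O)OC(=O)/C=C(\C)CC1(CC/C=C(\C)C=C)OCCO1 | intermediate
17 | N-lithio-(R)-4-benzyloxazolidin-2-one | [Li+].O=C1OC[C@@H](Cc2ccccc2)[N-]1 | intermediate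
18 | (R)-4-benzyl-3-[(2E,8E)-5,5-(ethylenedioxy)-3,9-dimethylundeca-2,8,10-trienoyl]oxazolidin-2-one (key-step precursor) | O=C1OC[C@@H](Cc2ccccc2)N1C(=O)/C=C(\C)CC1(CC/C=C(\C)C=C)OCCO1 | intermediate
19 | dimethylaluminium chelate of 18 (cation bound through both imide carbonyls, Me2AlCl2 counter-ion) | C[Al-]1(C)[O+]=C2OC[C@@H](Cc3ccccc3)N2C(=[O+]1)/C=C(\C)CC4(CC/C=C(\C)C=C)OCCO4.C[Al-](C)(Cl)Cl | intermediate
20 | (R)-4-benzyl-3-{[(4a'S,8'R,8a'R)-5',8a'-dimethyl-3',4',4a',7',8',8a'-hexahydro-1'H-spiro[1,3-dioxolane-2,2'-naphthalen]-8'-yl]carbonyl}oxazolidin-2-one (key-step product; eudesmane numbering: trans-fused, Δ3, 8-ketal, 1β-acyl, 10β-methyl, 5α-H) | O=C1OC[C@@H](Cc2ccccc2)N1C(=O)[C@@H]1CC=C(C)[C@@H]2CCC3(OCCO3)C[C@@]12C | intermediate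
21 | lithium peroxycarboxylate of 22 | [Li+].[O-]OC(=O)[C@@H]1CC=C(C)[C@@H]2CCC3(OCCO3)C[C@@]12C | intermediate
22 | (4a'S,8'R,8a'R)-5',8a'-dimethyl-3',4',4a',7',8',8a'-hexahydro-1'H-spiro[1,3-dioxolane-2,2'-naphthalene]-8'-carboxylic acid | OC(=O)[C@@H]1CC=C(C)[C@@H]2CCC3(OCCO3)C[C@@]12C | intermediate
23 | 2-thioxopyridin-1(2H)-yl ester of 22 | S=c1ccccn1OC(=O)[C@@H]1CC=C(C)[C@@H]2CCC3(OCCO3)C[C@@]12C | intermediate
24 | (4a'R,8a'R)-5',8a'-dimethyl-3',4',4a',7',8',8a'-hexahydro-1'H-spiro[1,3-dioxolane-2,2'-naphthalene] | C1CC=C(C)[C@@H]2CCC3(OCCO3)C[C@@]12C | intermediate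
25 | (4aR,8aR)-5,8a-dimethyl-3,4,4a,7,8,8a-hexahydronaphthalen-2(1H)-one (trans-fused; eudesmane C8 ketone, Δ3) | C1CC=C(C)[C@@H]2CCC(=O)C[C@@]12C | intermediate
26 | acetone | CC(C)=O | starting material
27 | lithium C7–C8 enolate of 25 | [Li+].C1CC=C(C)[C@@H]2CC=C([O-])C[C@@]12C | intermediate
28 | (4aR,8aR)-3-(2-hydroxypropan-2-yl)-5,8a-dimethyl-3,4,4a,7,8,8a-hexahydronaphthalen-2(1H)-one (epimers at ring C3, which is eudesmane C7) | C1CC=C(C)[C@@H]2CC(C(C)(C)O)C(=O)C[C@@]12C | intermediate
29 | tertiary methanesulfonate of 28 | C1CC=C(C)[C@@H]2CC(C(C)(C)OS(C)(=O)=O)C(=O)C[C@@]12C | intermediate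
30 | (4aR,8aR)-5,8a-dimethyl-3-(propan-2-ylidene)-3,4,4a,7,8,8a-hexahydronaphthalen-2(1H)-one (eudesma-3,7(11)-dien-8-one) | C1CC=C(C)[C@@H]2CC(=C(C)C)C(=O)C[C@@]12C | intermediate
31 | (4aR,5S,6R,8aR)-5,6-dihydroxy-5,8a-dimethyl-3-(propan-2-ylidene)octahydronaphthalen-2(1H)-one (3α,4α-dihydroxyeudesm-7(11)-en-8-one) | O[C@@H]1CC[C@]2(C)CC(=O)C(=C(C)C)C[C@H]2[C@]1(C)O | intermediate
32 | angelic acid, (Z)-2-methylbut-2-enoic acid | C/C=C(/C)C(=O)O | starting material
33 | (Z)-2-methylbut-2-enoic 2,4,6-trichlorobenzoic anhydride | C/C=C(/C)C(=O)OC(=O)c1c(Cl)cc(Cl)cc1Cl | intermediate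
34 | (3R,4S,5R,10R)-4-hydroxy-8-oxoeudesm-7(11)-en-3-yl (Z)-2-methylbut-2-enoate | C/C=C(/C)C(=O)O[C@@H]1CC[C@]2(C)CC(=O)C(=C(C)C)C[C@H]2[C@]1(C)O | intermediate
35 | (3R,4S,5R,10R)-11-hydroperoxy-4-hydroxy-8-oxoeudesm-6-en-3-yl (Z)-2-methylbut-2-enoate | C/C=C(/C)C(=O)O[C@@H]1CC[C@]2(C)CC(=O)C(C(C)(C)OO)=C[C@H]2[C@]1(C)O | target

Total step count: 18. Longest linear sequence: 18 steps (1 to 35); compounds 4, 8, 15, 26 and 32 enter as purchased materials.

Steps most likely to fail

First, step 10. The cycloaddition may stall or lose selectivity. The β,β-disubstituted dienophile is slow to react. The dioxolane can compete for the aluminium Lewis acid or be ionised by it. The axial ketal oxygen syn to the C10 methyl may erode the endo preference. The fallback drops both the Lewis acid and the auxiliary and sets out from ester 13. A thermal intramolecular Diels–Alder reaction (toluene, BHT, 180–200 °C, sealed tube) should give, after chromatographic removal of cis-fused material, the racemic trans-fused ethyl ester F1. Saponification (KOH, EtOH/H2O, reflux) gives the racemic acid F2. Classical resolution by crystallisation of the 1-phenylethylammonium salt F3 follows, with whichever enantiomer of the amine brings the wanted acid out of solution. Mild acidification returns the route at acid 22.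

Second, step 18. The ene reaction may show poor chemoselectivity, with singlet oxygen also attacking the angelate alkene, and the hydroperoxide may degrade on prolonged irradiation. The fallback changes the order so that no second reactive alkene is present during oxygenation, and sets out from diol 31. Photooxygenation under the conditions of step 18 should give the 11-hydroperoxy-3α,4α-dihydroxyeudesm-6-en-8-one F4. The hydroperoxide, more acidic and less hindered than the axial C3 hydroxyl, is capped selectively (TESCl, imidazole, DMF, −20 °C) as the triethylsilyl peroxide F5. Angeloylation of the C3 hydroxyl with anhydride 33 as in step 17 gives the silyl-peroxy angelate F6. Removal of silicon (HF·pyridine, THF, 0 °C) arrives at target 35.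

Third, step 17. Acylation of the hindered axial C3 hydroxyl may be slow, and the angeloyl unit can isomerise from Z to E while it waits. The fallback forms the ester bond first and builds the Z-alkene afterwards, and sets out from diol 31. Steglich esterification with 2-(diphenoxyphosphoryl)propanoic acid (DCC, DMAP, CH2Cl2) gives the 3-O-[2-(diphenoxyphosphoryl)propanoyl] ester F7. A Z-selective Horner–Wadsworth–Emmons reaction of this diaryl phosphonate with acetaldehyde (NaI, DBU, THF, −78 to 0 °C) returns the route at angelate 34.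

Further compounds

F1 | step 10 | racemic ethyl (4a'S*,8'R*,8a'R*)-5',8a'-dimethyl-3',4',4a',7',8',8a'-hexahydro-1'H-spiro[1,3-dioxolane-2,2'-naphthalene]-8'-carboxylate | CCOC(=O)[C@@H]1CC=C(C)[C@@H]2CCC3(OCCO3)C[C@@]12C.CCOC(=O)[C@H]1CC=C(C)[C@H]2CCC3(OCCO3)C[C@]12C
F2 | step 10 | racemic acid (22 with its enantiomer) | OC(=O)[C@@H]1CC=C(C)[C@@H]2CCC3(OCCO3)C[C@@]12C.OC(=O)[C@H]1CC=C(C)[C@H]2CCC3(OCCO3)C[C@]12C
F3 | step 10 | 1-phenylethylammonium salt of acid 22 (one enantiomer of the amine, whose configuration the SMILES omits) | [O-]C(=O)[C@@H]1CC=C(C)[C@@H]2CCC3(OCCO3)C[C@@]12C.CC([NH3+])c1ccccc1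
F4 | step 18 | (3R,4S,5R,10R)-11-hydroperoxy-3,4-dihydroxyeudesm-6-en-8-one | O[C@@H]1CC[C@]2(C)CC(=O)C(C(C)(C)OO)=C[C@H]2[C@]1(C)O
F5 | step 18 | (3R,4S,5R,10R)-3,4-dihydroxy-11-(triethylsilylperoxy)eudesm-6-en-8-one | O[C@@H]1CC[C@]2(C)CC(=O)C(C(C)(C)OO[Si](CC)(CC)CC)=C[C@H]2[C@]1(C)O
F6 | step 18 | (3R,4S,5R,10R)-4-hydroxy-8-oxo-11-(triethylsilylperoxy)eudesm-6-en-3-yl (Z)-2-methylbut-2-enoate | C/C=C(/C)C(=O)O[C@@H]1CC[C@]2(C)CC(=O)C(C(C)(C)OO[Si](CC)(CC)CC)=C[C@H]2[C@]1(C)O
F7 | step 17 | (3R,4S,5R,10R)-4-hydroxy-8-oxoeudesm-7(11)-en-3-yl 2-(diphenoxyphosphoryl)propanoate (mixture at the phosphonate α-carbon) | CC(C(=O)O[C@@H]1CC[C@]2(C)CC(=O)C(=C(C)C)C[C@H]2[C@]1(C)O)P(=O)(Oc1ccccc1)Oc1ccccc1
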